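**Plan** (atom numbers are those of the 6H-isochromene core of the target: C1, O2, C3, C4, C4a, C5, C6, C7, C8, C8a)
- Cuts: the C7–O aroyl ester (orsellinate last); the pyran O2–C3 bond (formyl oxygen onto an alkyne); the C5–C6 bond of the carbocycle; the C7–C8 bond (aldol); the C4a–C4 bond (Sonogashira).
- Forward: ethyl acetoacetate gives enynal 10, which holds C1, C3–C5, C8, C8a and the acrylate chain; aldol with the lactate-derived dioxolanone 12 and oxidation join C7–C8; the carbocycle then closes at C5–C6, the pyran ring follows, and esterification and deprotection finish.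
- Enabling feature: C5 is the γ-methyl of the C8 enone (C8=O, C8a=C4a, C5H3) and C7 bears no hydrogen, so base can only form the vinylogous enolate at C5; C6 is the lactate carboxyl carbon, five bonds away, held as the carbonyl of a 1,3-dioxolan-4-one ring that is chiral memory, acyl activation and mask of the C7 oxygen at once and leaves as pivalaldehyde in the ring closure.
- Stereochemistry: C7 comes from (R)-lactic acid by self-regeneration of the stereocentre (steps 7 and 8); the side-chain E alkene comes from the Wittig step.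

Key step: step 10

Remark: compounds 2 to 5, 10, 14 and 15 are drawn as one geometrical isomer of the tetrasubstituted alkene; any of the other isomer is carried along, because deprotonation in step 10 turns C8a–C4a into a single bond and both isomers should converge.

**Step 1**
Reactants: 1 ethyl acetoacetate
Product: 2 ethyl (2E)-3-chloro-2-formylbut-2-enoate
Conditions: POCl3, DMF, 0 → 50 °C; then aq. NaOAc, 0 °C
Reagents that add atoms: N,N-dimethylformamide CN(C)C=O; phosphoryl chloride O=P(Cl)(Cl)Cl; water O
Why: Vilsmeier–Haack (Arnold) chloroformylation of a β-keto ester, in which the enol is formylated at C2 and the ketone oxygen is exchanged for chloride through its O-iminium derivative.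

**Step 2**
Reactants: 2 ethyl (2E)-3-chloro-2-formylbut-2-enoate
Product: 3 ethyl (2E)-3-chloro-2-(dimethoxymethyl)but-2-enoate
Conditions: HC(OMe)3, MeOH, TsOH (cat.), rt
Reagents that add atoms: trimethyl orthoformate COC(OC)OC; methanol CO
Why: Acid-catalysed acetalisation with orthoformate as water scavenger masks the future C1 aldehyde so that the ester can be turned into the C8 aldehyde.

**Step 3**
Reactants: 3 ethyl (2E)-3-chloro-2-(dimethoxymethyl)but-2-enoate
Product: 4 (2Z)-3-chloro-2-(dimethoxymethyl)but-2-en-1-ol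
Conditions: i-Bu2AlH (2.2 equiv), CH2Cl2, −78 °C; Rochelle salt work-up
Reagents that add atoms: none
Why: Hydride reduction of an α,β-unsaturated ester to the allylic alcohol with i-Bu2AlH at low temperature, which should leave the vinyl chloride and the acetal untouched.

**Step 4**
Reactants: 4 (2Z)-3-chloro-2-(dimethoxymethyl)but-2-en-1-ol
Product: 5 (2Z)-3-chloro-2-(dimethoxymethyl)but-2-enal
Conditions: MnO2, CH2Cl2, rt
Reagents that add atoms: none
Why: Chemoselective MnO2 oxidation of an allylic alcohol to the enal under neutral conditions that the acetal tolerates.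

**Step 5**
Reactants: 6 3-(trimethylsilyl)prop-2-ynal; 7 tert-butyl (triphenylphosphoranylidene)acetate
Product: 9 tert-butyl (2E)-pent-2-en-4-ynoate, via silyl enyne ester 8 (not isolated)
Conditions: CH2Cl2, 0 °C → rt; then Bu4NF, AcOH, THF, 0 °C
Reagents that add atoms: none
Why: Wittig olefination with a stabilised ylide should give the E enoate, and buffered fluoride desilylation frees the terminal alkyne without touching the ester.

**Step 6**
Reactants: 5 (2Z)-3-chloro-2-(dimethoxymethyl)but-2-enal; 9 tert-butyl (2E)-pent-2-en-4-ynoate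
Product: 10 tert-butyl (2E,6Z)-7-(dimethoxymethyl)-6-methyl-8-oxoocta-2,6-dien-4-ynoate
Conditions: PdCl2(PPh3)2 (5 mol%), CuI (10 mol%), Et3N, THF, rt → 40 °C
Reagents that add atoms: none
Why: Sonogashira coupling of a β-chloro enal, a vinylogous acid chloride that should undergo ready oxidative addition, with a terminal alkyne forms the C4a–C4 bond.

**Step 7**
Reactants: 11 (R)-lactic acid
Product: 12 (2R,5R)-2-tert-butyl-5-methyl-1,3-dioxolan-4-one
Conditions: pivalaldehyde, TsOH (cat.), H2SO4 (cat.), pentane, reflux, Dean–Stark; crystallisation from pentane/Et2O at −78 °C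
Reagents that add atoms: pivalaldehyde CC(C)(C)C=O
Why: Seebach acetalisation of an α-hydroxy acid under thermodynamic control should favour the cis dioxolanone, which is purified by crystallisation and stores the lactate configuration at the acetal carbon.

**Step 8**
Reactants: 12 (2R,5R)-2-tert-butyl-5-methyl-1,3-dioxolan-4-one; 10 tert-butyl (2E,6Z)-7-(dimethoxymethyl)-6-methyl-8-oxoocta-2,6-dien-4-ynoate
Product: 14 tert-butyl (2E,6Z)-8-[(2R,4S)-2-tert-butyl-4-methyl-5-oxo-1,3-dioxolan-4-yl]-7-(dimethoxymethyl)-8-hydroxy-6-methylocta-2,6-dien-4-ynoate (both C8 epimers), via lithium enolate 13 (not isolated)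
Conditions: LiN(i-Pr)2, THF, −78 °C; then 10, −78 °C; AcOH quench at −78 °C
Reagents that add atoms: none
Why: Seebach aldol reaction (self-regeneration of stereocentres), in which the aldehyde should add to enolate 13 on the face opposite the tert-butyl group, so that the quaternary centre (C7 of the target) is set with overall retention under control of the acetal centre; the carbinol centre is removed in step 9.

**Step 9**
Reactants: 14 aldol adduct
Product: 15 tert-butyl (2E,6E)-8-[(2R,4S)-2-tert-butyl-4-methyl-5-oxo-1,3-dioxolan-4-yl]-7-(dimethoxymethyl)-6-methyl-8-oxoocta-2,6-dien-4-ynoate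
Conditions: Dess–Martin periodinane, NaHCO3, CH2Cl2, 0 °C → rt
Reagents that add atoms: none
Why: Dess–Martin oxidation of the secondary allylic alcohol under buffered, non-basic conditions should avoid retro-aldol cleavage and gives the C8 ketone that makes C5–H acidic.

**Step 10**
Reactants: 15 keto dioxolanone
Product: 17 tert-butyl (2E)-5-[(4R)-2-(dimethoxymethyl)-4,5-dihydroxy-4-methyl-3-oxocyclohexa-1,5-dien-1-yl]pent-2-en-4-ynoate, via lithium dienolate 16 (not isolated)
Conditions: LiN(SiMe3)2 (2.2 equiv), THF, −78 → 0 °C; AcOH quench at −78 °C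
Reagents that add atoms: none
Why: Proposed new method: the base removes a proton from the C5 methyl group, the γ position of the C8 enone, and the terminal carbon of dienolate 16 adds to the lactone carbonyl C6 of the dioxolanone; collapse of the tetrahedral adduct expels the acetal oxygen, the hemiacetal alkoxide loses pivalaldehyde to unveil the C7 oxide, and the new 1,3-dicarbonyl system is held as its stabilised enolate until the quench. The closest known reaction types are the Dieckmann condensation and its vinylogous variants (γ-acylation of dienolates, lateral-metalation Claisen annulation of ortho-toluoyl ketones), together with the Claisen-type self-acylation known for lithium enolates of 2-tert-butyl-1,3-dioxolan-4-ones, which indicates that this lactone carbonyl accepts enolate carbon nucleophiles at low temperature. The six-membered carbocycle closes in the 6-(enolendo)-exo-trig mode. No stereocentre is created: C7 is quaternary and cannot enolise, so the configuration relayed from (R)-lactic acid in step 8 is kept while the auxiliary ring is destroyed. The step needs γ- over α-acylation and C- over O-acylation, which the tether secures because attack by C8a or by the enolate oxygen would give a four-membered ring, attack on the lactone and not on the remote, hindered tert-butyl ester, and the dienolate geometry with C7 and C4a cis across C8=C8a, which lithium chelation between the enolate oxygen and an acetal oxygen and reversible proton transfer at 0 °C should provide.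

**Step 11**
Reactants: 17 cyclohexadienone acetal
Product: 19 tert-butyl (2E)-3-[(7R)-7-hydroxy-7-methyl-6,8-dioxo-7,8-dihydro-6H-isochromen-3-yl]prop-2-enoate, via formyl dienone 18 (not isolated)
Conditions: 1 M aq. HCl, THF, 0 °C → rt; then pH 7 phosphate buffer, CuI (10 mol%), MeCN, rt
Reagents that add atoms: water O
Why: Acetal hydrolysis gives the 2-alkynyl formyl dienone 18, whose carbonyl oxygen should add 6-endo-dig to the copper-activated alkyne, the known cycloisomerisation of such vinylogous acids to the azaphilone pyran ring.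

**Step 12**
Reactants: 20 methyl orsellinate
Product: 21 methyl 2,4-bis(methoxymethoxy)-6-methylbenzoate
Conditions: NaH, MeOCH2Cl, DMF, 0 °C → rt
Reagents that add atoms: chloromethyl methyl ether COCCl
Why: Williamson-type O-alkylation of both phenoxides gives small, acid-labile methoxymethyl ethers, with NaH needed for the hydrogen-bonded ortho phenol.

**Step 13**
Reactants: 21 methyl 2,4-bis(methoxymethoxy)-6-methylbenzoate
Product: 22 2,4-bis(methoxymethoxy)-6-methylbenzoic acid
Conditions: KOH, MeOH/H2O, reflux; then cold aq. HCl to pH 4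
Reagents that add atoms: potassium hydroxide [K+].[OH-]
Why: Saponification of the hindered methyl benzoate under forcing basic conditions that the methoxymethyl ethers tolerate, with a brief cold acidification.

**Step 14**
Reactants: 22 2,4-bis(methoxymethoxy)-6-methylbenzoic acid; 19 azaphilone alcohol
Product: 24 (7R)-3-[(1E)-3-tert-butoxy-3-oxoprop-1-en-1-yl]-7-methyl-6,8-dioxo-7,8-dihydro-6H-isochromen-7-yl 2,4-bis(methoxymethoxy)-6-methylbenzoate, via aroyl chloride 23 (not isolated)
Conditions: 1-chloro-N,N,2-trimethylprop-1-en-1-amine, CH2Cl2, 0 °C → rt; then 19, DMAP, Et3N, CH2Cl2, 0 → 40 °C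
Reagents that add atoms: none
Why: Neutral acid chloride formation with Ghosez reagent followed by DMAP-catalysed acylation of the tertiary C7 alcohol, the known type of 7-O-acylation of azaphilone alcohols, in which the electron-rich aroyl chloride can react through an acylium-like species and C7 is not touched.

**Step 15**
Reactants: 24 protected mitorubrinic ester
Product: 25 mitorubrinic acid
Conditions: CF3CO2H/CH2Cl2/H2O (10:30:1), 0 °C → rt
Reagents that add atoms: none
Why: Acidolysis should remove the tert-butyl ester as isobutene and both methoxymethyl ethers in one operation, under acidic conditions that the azaphilone core and the aryl ester are expected to tolerate.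

**Compound list**
1 | ethyl acetoacetate | CCOC(=O)CC(C)=O | starting material
2 | ethyl (2E)-3-chloro-2-formylbut-2-enoate | CCOC(=O)/C(C=O)=C(/Cl)C | intermediate
3 | ethyl (2E)-3-chloro-2-(dimethoxymethyl)but-2-enoate | CCOC(=O)/C(C(OC)OC)=C(/Cl)C | intermediate
4 | (2Z)-3-chloro-2-(dimethoxymethyl)but-2-en-1-ol | OC/C(C(OC)OC)=C(/Cl)C | intermediate
5 | (2Z)-3-chloro-2-(dimethoxymethyl)but-2-enal | O=C/C(C(OC)OC)=C(/Cl)C | intermediate
6 | 3-(trimethylsilyl)prop-2-ynal | C[Si](C)(C)C#CC=O | starting material
7 | tert-butyl (triphenylphosphoranylidene)acetate | CC(C)(C)OC(=O)C=P(c1ccccc1)(c1ccccc1)c1ccccc1 | starting material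
8 | tert-butyl (2E)-5-(trimethylsilyl)pent-2-en-4-ynoate | C[Si](C)(C)C#C/C=C/C(=O)OC(C)(C)C | intermediate
9 | tert-butyl (2E)-pent-2-en-4-ynoate | C#C/C=C/C(=O)OC(C)(C)C | intermediate
10 | tert-butyl (2E,6Z)-7-(dimethoxymethyl)-6-methyl-8-oxoocta-2,6-dien-4-ynoate | O=C/C(C(OC)OC)=C(/C#C/C=C/C(=O)OC(C)(C)C)C | intermediate
11 | (R)-lactic acid | C[C@@H](O)C(=O)O | starting material
12 | (2R,5R)-2-tert-butyl-5-methyl-1,3-dioxolan-4-one | C[C@H]1O[C@@H](C(C)(C)C)OC1=O | intermediate
13 | lithium (2R)-2-tert-butyl-5-methyl-1,3-dioxol-4-olate | CC1=C([O-])O[C@H](C(C)(C)C)O1.[Li+] | intermediate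
14 | tert-butyl (2E,6Z)-8-[(2R,4S)-2-tert-butyl-4-methyl-5-oxo-1,3-dioxolan-4-yl]-7-(dimethoxymethyl)-8-hydroxy-6-methylocta-2,6-dien-4-ynoate (both C8 epimers) | CC(C)(C)[C@@H]1O[C@](C(O)/C(C(OC)OC)=C(\C)C#C/C=C/C(=O)OC(C)(C)C)(C)C(=O)O1 | intermediate
15 | tert-butyl (2E,6E)-8-[(2R,4S)-2-tert-butyl-4-methyl-5-oxo-1,3-dioxolan-4-yl]-7-(dimethoxymethyl)-6-methyl-8-oxoocta-2,6-dien-4-ynoate | CC(C)(C)[C@@H]1O[C@](C(=O)/C(C(OC)OC)=C(\C)C#C/C=C/C(=O)OC(C)(C)C)(C)C(=O)O1 | intermediate
16 | lithium dienolate of 15 (enolate oxygen on C8, double bonds C8=C8a and C4a=C5H2, C7 and C4a cis across C8=C8a) | [Li+].[O-]/C(=C(\C(OC)OC)C(=C)C#C/C=C/C(=O)OC(C)(C)C)[C@]1(C)O[C@@H](C(C)(C)C)OC1=O | intermediate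
17 | tert-butyl (2E)-5-[(4R)-2-(dimethoxymethyl)-4,5-dihydroxy-4-methyl-3-oxocyclohexa-1,5-dien-1-yl]pent-2-en-4-ynoate | C[C@@]1(O)C(O)=CC(C#C/C=C/C(=O)OC(C)(C)C)=C(C(OC)OC)C1=O | intermediate
18 | tert-butyl (2E)-5-[(4R)-2-formyl-4,5-dihydroxy-4-methyl-3-oxocyclohexa-1,5-dien-1-yl]pent-2-en-4-ynoate | C[C@@]1(O)C(O)=CC(C#C/C=C/C(=O)OC(C)(C)C)=C(C=O)C1=O | intermediate
19 | tert-butyl (2E)-3-[(7R)-7-hydroxy-7-methyl-6,8-dioxo-7,8-dihydro-6H-isochromen-3-yl]prop-2-enoate | C[C@@]1(O)C(=O)C=C2C=C(/C=C/C(=O)OC(C)(C)C)OC=C2C1=O | intermediate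
20 | methyl orsellinate (methyl 2,4-dihydroxy-6-methylbenzoate) | COC(=O)c1c(C)cc(O)cc1O | starting material
21 | methyl 2,4-bis(methoxymethoxy)-6-methylbenzoate | COC(=O)c1c(C)cc(OCOC)cc1OCOC | intermediate
22 | 2,4-bis(methoxymethoxy)-6-methylbenzoic acid | OC(=O)c1c(C)cc(OCOC)cc1OCOC | intermediate
23 | 2,4-bis(methoxymethoxy)-6-methylbenzoyl chloride | ClC(=O)c1c(C)cc(OCOC)cc1OCOC | intermediate
24 | (7R)-3-[(1E)-3-tert-butoxy-3-oxoprop-1-en-1-yl]-7-methyl-6,8-dioxo-7,8-dihydro-6H-isochromen-7-yl 2,4-bis(methoxymethoxy)-6-methylbenzoate | Cc1cc(OCOC)cc(OCOC)c1C(=O)O[C@]1(C)C(=O)C=C2C=C(/C=C/C(=O)OC(C)(C)C)OC=C2C1=O | intermediate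
25 | mitorubrinic acid | Cc1cc(O)cc(O)c1C(=O)O[C@]1(C)C(=O)C=C2C=C(/C=C/C(=O)O)OC=C2C1=O | target

**Step count**
Total: 15 steps. Longest linear sequence: 11 steps (1, 2, 3, 4, 6, 8, 9, 10, 11, 14, 15).

**Steps most likely to fail**

Step 10 (Proposed new method).
- What may go wrong: deprotonation may give the dienolate geometry in which C7 and C4a are trans across C8=C8a and cannot reach each other. The stabilised carbanion may fail to add to the hindered lactone carbonyl. The liberated C7 alkoxide may start retro-Claisen cleavage or an α-ketol shift before the quench.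
- Fallback (known chemistry, oxidative dearomatisation of a resorcinol aldehyde): it sets out from alkyne 9. Vilsmeier formylation of 5-bromo-2-methylbenzene-1,3-diol would give 6-bromo-2,4-dihydroxy-3-methylbenzaldehyde F1. Sonogashira coupling of this bromide with 9 (PdCl2(PPh3)2, CuI, Et3N) would give tert-butyl (2E)-5-(2-formyl-3,5-dihydroxy-4-methylphenyl)pent-2-en-4-ynoate F2. Copper-mediated enantioselective hydroxylative dearomatisation ([Cu(MeCN)4]PF6, (−)-sparteine, O2, i-Pr2NEt, DMAP, CH2Cl2, −78 °C) should then deliver formyl dienone 18, which cyclises under the buffer conditions of step 11. The route is rejoined at 19. The sense of induction would have to be confirmed and the other ligand enantiomer used if needed.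

Step 14.
- What may go wrong: acylation of the hindered tertiary alcohol, flanked by two carbonyl groups, by a 2,6-disubstituted aroyl chloride may be slower than base- or nucleophile-induced degradation of the azaphilone.
- Fallback (the ester is made before the rings): it sets out from ketone 15. Acid-catalysed methanolysis of the dioxolanone (camphorsulfonic acid, MeOH) would give 10-tert-butyl 1-methyl (2S,4E,8E)-4-(dimethoxymethyl)-2-hydroxy-2,5-dimethyl-3-oxodeca-4,8-dien-6-ynedioate F3. Acylation of its tertiary alcohol with 23 under forcing conditions that this open-chain compound should bear (DMAP, pyridine, 50 °C) would give 10-tert-butyl 1-methyl (2S,4E,8E)-2-{[2,4-bis(methoxymethoxy)-6-methylbenzoyl]oxy}-4-(dimethoxymethyl)-2,5-dimethyl-3-oxodeca-4,8-dien-6-ynedioate F4. LiN(SiMe3)2 would then close the carbocycle on the methyl ester in the manner of step 10 to give (1R)-4-[(3E)-5-tert-butoxy-5-oxopent-3-en-1-yn-1-yl]-3-(dimethoxymethyl)-6-hydroxy-1-methyl-2-oxocyclohexa-3,5-dien-1-yl 2,4-bis(methoxymethoxy)-6-methylbenzoate F5. Mild acetal hydrolysis and copper-catalysed cycloisomerisation as in step 11 would lead to 24, where the route is rejoined.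

Step 8.
- What may go wrong: addition to the crowded formyl group on a fully substituted alkene may be slow, the enolate may instead remove a γ-proton from 10, and the adduct may revert by retro-aldol reaction on warming.
- Fallback (acylation in place of aldol and oxidation): it sets out from aldehyde 10. Pinnick oxidation (NaClO2, NaH2PO4, 2-methylbut-2-ene) would give (2E,6E)-8-tert-butoxy-2-(dimethoxymethyl)-3-methyl-8-oxoocta-2,6-dien-4-ynoic acid F6. Ghosez reagent would convert it into tert-butyl (2E,6E)-8-chloro-7-(dimethoxymethyl)-6-methyl-8-oxoocta-2,6-dien-4-ynoate F7. C-acylation of lithium enolate 13 with this acid chloride at −78 °C, again anti to the tert-butyl group, would give ketone 15 directly, where the route is rejoined.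

**Further compounds**
F1 | step 10 | 6-bromo-2,4-dihydroxy-3-methylbenzaldehyde | O=Cc1c(O)c(C)c(O)cc1Br
F2 | step 10 | tert-butyl (2E)-5-(2-formyl-3,5-dihydroxy-4-methylphenyl)pent-2-en-4-ynoate | O=Cc1c(O)c(C)c(O)cc1C#C/C=C/C(=O)OC(C)(C)C
F3 | step 14 | 10-tert-butyl 1-methyl (2S,4E,8E)-4-(dimethoxymethyl)-2-hydroxy-2,5-dimethyl-3-oxodeca-4,8-dien-6-ynedioate | COC(=O)[C@@](C)(O)C(=O)/C(C(OC)OC)=C(\C)C#C/C=C/C(=O)OC(C)(C)C
F4 | step 14 | 10-tert-butyl 1-methyl (2S,4E,8E)-2-{[2,4-bis(methoxymethoxy)-6-methylbenzoyl]oxy}-4-(dimethoxymethyl)-2,5-dimethyl-3-oxodeca-4,8-dien-6-ynedioate | COC(=O)[C@@](C)(OC(=O)c1c(C)cc(OCOC)cc1OCOC)C(=O)/C(C(OC)OC)=C(\C)C#C/C=C/C(=O)OC(C)(C)C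
F5 | step 14 | (1R)-4-[(3E)-5-tert-butoxy-5-oxopent-3-en-1-yn-1-yl]-3-(dimethoxymethyl)-6-hydroxy-1-methyl-2-oxocyclohexa-3,5-dien-1-yl 2,4-bis(methoxymethoxy)-6-methylbenzoate | C[C@@]1(OC(=O)c2c(C)cc(OCOC)cc2OCOC)C(O)=CC(C#C/C=C/C(=O)OC(C)(C)C)=C(C(OC)OC)C1=O
F6 | step 8 | (2E,6E)-8-tert-butoxy-2-(dimethoxymethyl)-3-methyl-8-oxoocta-2,6-dien-4-ynoic acid | OC(=O)/C(C(OC)OC)=C(/C#C/C=C/C(=O)OC(C)(C)C)C
F7 | step 8 | tert-butyl (2E,6E)-8-chloro-7-(dimethoxymethyl)-6-methyl-8-oxoocta-2,6-dien-4-ynoate | ClC(=O)/C(C(OC)OC)=C(/C#C/C=C/C(=O)OC(C)(C)C)C
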